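**Assumption:** the SMILES is read as the cis-fused (6aR,11aR)-pterocarpan, and 5-bromo-2,4-dihydroxybenzaldehyde, 3-chloro-3-methylbut-1-yne and (S)-4-benzyloxazolidin-2-one are taken as catalogue chemicals.

## Retrosynthetic overview

1. Ring C (dihydrofuran, O11–C11a) is closed last by ionising a 2'-hydroxyisoflavan-4-ol; only the cis fusion can form, so C6a dictates C11a.
2. The pyran on ring D comes from an aryl 1,1-dimethylpropargyl ether (Claisen, then 6π closure) on the isoflavan; ring B comes from a Mitsunobu etherification.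
3. The C6a–C11a bond is made by an Evans syn-aldol between ring A aldehyde 7 and the (S)-oxazolidinone imide 23 of the ring D arylacetic acid; this sets C6a.
4. Aldehyde 7 comes from resorcinol and 3-methylbut-2-enoic acid (chromanone, chromene, ortho-formylation); imide 23 comes from 5-bromo-2,4-dihydroxybenzaldehyde (Dakin oxidation, Claisen prenylation, Br to CH2CO2H).
5. Ring order: pyran on ring A, then ring B, then pyran on ring D, then ring C.

Abbreviations in names: allyloxy = prop-2-en-1-yloxy; prenyl = 3-methylbut-2-en-1-yl; TBSO = (tert-butyldimethylsilyl)oxy; TIPSO = (triisopropylsilyl)oxy.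

## Route

### Ring A aldehyde

Step 1
Reactants: 1 resorcinol; 2 3-methylbut-2-enoic acid
Product: 3 7-hydroxy-2,2-dimethylchroman-4-one
Conditions: P2O5, MeSO3H, 70 °C
Reagents that add atoms: none
Why: Friedel–Crafts acylation para to one hydroxyl followed by intramolecular oxa-Michael addition closes the pyranone in one pot.

Step 2
Reactants: 3 7-hydroxy-2,2-dimethylchroman-4-one
Product: 4 2,2-dimethylchromane-4,7-diol (racemic)
Conditions: LiAlH4 (excess), THF, 0 °C → rt; Rochelle salt work-up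
Reagents that add atoms: none
Why: Hydride reduction of the aryl ketone; the excess covers the hydride consumed by the phenol.

Step 3
Reactants: 4 2,2-dimethylchromane-4,7-diol
Product: 5 2,2-dimethyl-2H-chromen-7-ol
Conditions: p-TsOH·H2O (cat.), toluene, 80 °C
Reagents that add atoms: none
Why: Acid-catalysed E1 dehydration of a p-hydroxybenzylic alcohol gives the conjugated chromene.

Step 4
Reactants: 5 2,2-dimethyl-2H-chromen-7-ol
Product: 6 7-hydroxy-2,2-dimethyl-2H-chromene-6-carbaldehyde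
Conditions: MgCl2, Et3N, paraformaldehyde, MeCN, reflux
Reagents that add atoms: paraformaldehyde (as formaldehyde), C=O
Why: Magnesium phenoxide ortho-formylation (Casnati–Skattebøl) is ortho-specific and prefers the less hindered C6 over C8, which sits between two oxygens.

Step 5
Reactants: 6 7-hydroxy-2,2-dimethyl-2H-chromene-6-carbaldehyde
Product: 7 7-(TBSO)-2,2-dimethyl-2H-chromene-6-carbaldehyde
Conditions: TBSCl, imidazole, DMAP (cat.), DMF, rt
Reagents that add atoms: tert-butyldimethylsilyl chloride, CC(C)(C)[Si](C)(C)Cl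
Why: Phenol silylation gives a fluoride-labile group that can later be removed in the presence of allyl ethers.

### Ring D arylacetyl imide

Step 6
Reactants: 8 5-bromo-2,4-dihydroxybenzaldehyde
Product: 9 5-bromo-2-hydroxy-4-[(2-methylbut-3-yn-2-yl)oxy]benzaldehyde
Conditions: 3-chloro-3-methylbut-1-yne, K2CO3, KI, CuI (cat.), acetone, 55 °C
Reagents that add atoms: 3-chloro-3-methylbut-1-yne, CC(C)(Cl)C#C
Why: Copper-assisted propargylic etherification occurs at the 4-OH because the 2-OH is hydrogen-bonded to the aldehyde.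

Step 7
Reactants: 9 5-bromo-2-hydroxy-4-[(2-methylbut-3-yn-2-yl)oxy]benzaldehyde
Product: 10 2-(allyloxy)-5-bromo-4-[(2-methylbut-3-yn-2-yl)oxy]benzaldehyde
Conditions: allyl bromide, K2CO3, DMF, rt
Reagents that add atoms: allyl bromide, C=CCBr
Why: Williamson etherification of the remaining phenol; room temperature keeps the propargyl ether from rearranging.

Step 8
Reactants: 10 2-(allyloxy)-5-bromo-4-[(2-methylbut-3-yn-2-yl)oxy]benzaldehyde
Product: 12 2-(allyloxy)-5-bromo-4-[(2-methylbut-3-yn-2-yl)oxy]phenol, via aryl formate 11 (not isolated)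
Conditions: mCPBA, CH2Cl2, 0 °C → rt; then K2CO3 (cat.), MeOH, rt
Reagents that add atoms: mCPBA, OOC(=O)c1cccc(Cl)c1
Why: Dakin-type Baeyer–Villiger oxidation, in which the electron-rich aryl group migrates faster than the peracid attacks the monosubstituted alkene or the alkyne; the formate is then methanolysed.

Step 9
Reactants: 12 2-(allyloxy)-5-bromo-4-[(2-methylbut-3-yn-2-yl)oxy]phenol
Product: 13 [2-(allyloxy)-5-bromo-4-[(2-methylbut-3-yn-2-yl)oxy]phenoxy]triisopropylsilane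
Conditions: TIPSCl, imidazole, DMF, rt
Reagents that add atoms: triisopropylsilyl chloride, CC(C)[Si](Cl)(C(C)C)C(C)C
Why: Silylation marks the future chromene oxygen (C8–O) with a robust group that is orthogonal to allyl ethers.

Step 10
Reactants: 13 [2-(allyloxy)-5-bromo-4-[(2-methylbut-3-yn-2-yl)oxy]phenoxy]triisopropylsilane
Product: 14 [2-(allyloxy)-5-bromo-4-[(2-methylbut-3-en-2-yl)oxy]phenoxy]triisopropylsilane
Conditions: H2 (1 atm), Pd/CaCO3 poisoned with Pb(OAc)2, quinoline, EtOAc, rt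
Reagents that add atoms: none
Why: Lindlar semi-hydrogenation stops at the alkene and leaves the aryl bromide and allyl ether untouched.

Step 11
Reactants: 14 [2-(allyloxy)-5-bromo-4-[(2-methylbut-3-en-2-yl)oxy]phenoxy]triisopropylsilane
Product: 15 3-(allyloxy)-6-bromo-2-prenyl-4-(TIPSO)phenol
Conditions: N,N-diethylaniline, 120 °C
Reagents that add atoms: none
Why: Aromatic Claisen rearrangement of the 1,1-dimethylallyl ether delivers a normal prenyl group to the only free ortho carbon, the other being blocked by bromine.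

Step 12
Reactants: 15 3-(allyloxy)-6-bromo-2-prenyl-4-(TIPSO)phenol
Product: 16 [2,4-bis(allyloxy)-5-bromo-3-prenylphenoxy]triisopropylsilane
Conditions: allyl bromide, K2CO3, acetone, reflux
Reagents that add atoms: allyl bromide, C=CCBr
Why: Williamson etherification of the liberated phenol, so both oxygens flanking the prenyl group carry non-migrating allyl groups.

Step 13
Reactants: 16 [2,4-bis(allyloxy)-5-bromo-3-prenylphenoxy]triisopropylsilane
Product: 18 2-[2,4-bis(allyloxy)-3-prenyl-5-(TIPSO)phenyl]ethan-1-ol, via aryllithium 17 (not isolated)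
Conditions: n-BuLi, THF, −78 °C; then ethylene oxide, BF3·OEt2, −78 °C
Reagents that add atoms: ethylene oxide, C1CO1
Why: Bromine–lithium exchange is faster at −78 °C than any reaction with the allyl ethers, and the BF3-activated epoxide is opened at that temperature before the ortho-allyloxy aryllithium can cyclise.

Step 14
Reactants: 18 2-[2,4-bis(allyloxy)-3-prenyl-5-(TIPSO)phenyl]ethan-1-ol
Product: 19 2-[2,4-bis(allyloxy)-3-prenyl-5-(TIPSO)phenyl]acetaldehyde
Conditions: Dess–Martin periodinane, CH2Cl2, 0 °C → rt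
Reagents that add atoms: none
Why: Dess–Martin oxidation of a primary alcohol is neutral and does not touch the alkenes or the silyl ether.

Step 15
Reactants: 19 2-[2,4-bis(allyloxy)-3-prenyl-5-(TIPSO)phenyl]acetaldehyde
Product: 20 2-[2,4-bis(allyloxy)-3-prenyl-5-(TIPSO)phenyl]acetic acid
Conditions: NaClO2, NaH2PO4, 2-methylbut-2-ene, t-BuOH/H2O, rt
Reagents that add atoms: sodium chlorite, [Na+].[O-]Cl=O
Why: Pinnick oxidation, with excess 2-methylbut-2-ene scavenging HOCl so the prenyl and allyl alkenes survive.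

Step 16
Reactants: 20 2-[2,4-bis(allyloxy)-3-prenyl-5-(TIPSO)phenyl]acetic acid; 21 (S)-4-benzyloxazolidin-2-one
Product: 23 (S)-4-benzyl-3-{2-[2,4-bis(allyloxy)-3-prenyl-5-(TIPSO)phenyl]acetyl}oxazolidin-2-one, via mixed pivalic anhydride 22 (not isolated)
Conditions: PivCl, Et3N, THF, −20 °C; then 21, LiCl, rt
Reagents that add atoms: none
Why: Mixed-anhydride N-acylation with LiCl/Et3N attaches the auxiliary without strong base.

### Fragment union and endgame

Step 17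
Reactants: 23 (S)-4-benzyl-3-{2-[2,4-bis(allyloxy)-3-prenyl-5-(TIPSO)phenyl]acetyl}oxazolidin-2-one; 7 7-(TBSO)-2,2-dimethyl-2H-chromene-6-carbaldehyde
Product: 26 (S)-4-benzyl-3-{(2S,3S)-2-[2,4-bis(allyloxy)-3-prenyl-5-(TIPSO)phenyl]-3-hydroxy-3-[7-(TBSO)-2,2-dimethyl-2H-chromen-6-yl]propanoyl}oxazolidin-2-one, via Z-dibutylboron enolate 24 (not isolated), via dibutylboron aldolate 25 (not isolated)
Conditions: Bu2BOTf, i-Pr2NEt, CH2Cl2, −78 → 0 °C; then 7, −78 → 0 °C; then pH 7 buffer, MeOH, 30% H2O2, 0 °C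
Reagents that add atoms: none
Why: Evans syn-aldol through a Zimmerman–Traxler chair of the Z-boron enolate, where the (S)-benzyl auxiliary shields one enolate face and gives the (2S,3S) adduct; C2 becomes C6a (R) of the target.

Step 18
Reactants: 26 the (2S,3S) aldol adduct
Product: 27 (S)-4-benzyl-3-{(2S,3S)-2-[2,4-bis(allyloxy)-3-prenyl-5-(TIPSO)phenyl]-3-(TBSO)-3-[7-(TBSO)-2,2-dimethyl-2H-chromen-6-yl]propanoyl}oxazolidin-2-one
Conditions: TBSOTf, 2,6-lutidine, CH2Cl2, −78 → 0 °C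
Reagents that add atoms: tert-butyldimethylsilyl triflate, CC(C)(C)[Si](C)(C)OS(=O)(=O)C(F)(F)F
Why: Silylation of the benzylic carbinol blocks retro-aldol cleavage and later o-quinone methide formation; it also re-silylates any ring A phenol lost in the oxidative work-up.

Step 19
Reactants: 27 the silylated aldol imide
Product: 28 (2R,3S)-2-[2,4-bis(allyloxy)-3-prenyl-5-(TIPSO)phenyl]-3-(TBSO)-3-[7-(TBSO)-2,2-dimethyl-2H-chromen-6-yl]propan-1-ol
Conditions: LiBH4, MeOH (1 equiv), THF, 0 °C → rt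
Reagents that add atoms: none
Why: Reductive cleavage of the imide gives the primary alcohol and releases the auxiliary; the stereocentre is untouched and its descriptor changes only by priority.

Step 20
Reactants: 28 the bis-aryl-silylated primary alcohol
Product: 29 (2R,3S)-2-[2,4-bis(allyloxy)-5-hydroxy-3-prenylphenyl]-3-(TBSO)-3-(7-hydroxy-2,2-dimethyl-2H-chromen-6-yl)propan-1-ol
Conditions: TBAF, AcOH (1:1), THF, 0 °C
Reagents that add atoms: none
Why: Phenolic silyl ethers are cleaved by fluoride far faster than the hindered secondary alkyl silyl ether, and the acetic acid buffer prevents silyl migration to the primary alcohol.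

Step 21
Reactants: 29 the diphenol alcohol
Product: 30 2,4-bis(allyloxy)-5-[(6S,7R)-6-(TBSO)-2,2-dimethyl-7,8-dihydro-2H,6H-pyrano[3,2-g]chromen-7-yl]-3-prenylphenol (trans-isoflavan; 3R,4S in isoflavan numbering)
Conditions: PPh3, DIAD, THF (0.01 M), 0 °C → rt
Reagents that add atoms: none
Why: Mitsunobu etherification of the primary alcohol by the ring A phenol closes ring B (6-exo); the ring D phenol cannot reach the activated carbon and no stereocentre is involved.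

Step 22
Reactants: 30 the trans-isoflavan phenol
Product: 31 (6S,7R)-7-{2,4-bis(allyloxy)-5-[(2-methylbut-3-yn-2-yl)oxy]-3-prenylphenyl}-6-(TBSO)-2,2-dimethyl-7,8-dihydro-2H,6H-pyrano[3,2-g]chromene
Conditions: 3-chloro-3-methylbut-1-yne, DBU, CuCl2·2H2O (cat.), MeCN, 0 °C → rt
Reagents that add atoms: 3-chloro-3-methylbut-1-yne, CC(C)(Cl)C#C
Why: Copper-catalysed propargylic etherification of the only free phenol; the neighbouring allyl ether cannot migrate under base.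

Step 23
Reactants: 31 the aryl propargyl ether
Product: 32 (6S,7R)-7-[6,8-bis(allyloxy)-2,2-dimethyl-7-prenyl-2H-chromen-5-yl]-6-(TBSO)-2,2-dimethyl-7,8-dihydro-2H,6H-pyrano[3,2-g]chromene
Conditions: o-xylene, 140 °C
Reagents that add atoms: none
Why: Aryl propargyl ether Claisen rearrangement, 1,5-hydrogen shift and oxa-6π electrocyclisation build the chromene at the only free ortho carbon (C7); the allyl ethers have both ortho and para positions blocked.

Step 24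
Reactants: 32 the bis-chromene bis-allyl ether
Product: 33 5-[(6S,7R)-6-(TBSO)-2,2-dimethyl-7,8-dihydro-2H,6H-pyrano[3,2-g]chromen-7-yl]-2,2-dimethyl-7-prenyl-2H-chromene-6,8-diol
Conditions: Pd(PPh3)4 (5 mol %), morpholine, THF, rt
Reagents that add atoms: none
Why: Tsuji–Trost deallylation with zerovalent palladium frees both phenols under neutral conditions while the benzylic silyl ether stays in place.

Step 25
Reactants: 33 the bisphenol silyl ether
Product: 35 Lespecyrtin E4, the (6aR,11aR)-pterocarpan, via isoflavan-4-ol 34 (not isolated)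
Conditions: TBAF, THF, 0 °C → rt; then PPTS (cat.), CH2Cl2, rt
Reagents that add atoms: none
Why: After desilylation, acid ionises the p-alkoxybenzylic alcohol (SN1) and the free 2'-phenol traps the cation at once in a 5-exo closure; only the cis-fused ring can form, so C6a (R) sets C11a (R).

## Compound list

1 | resorcinol | Oc1cccc(O)c1 | starting material
2 | 3-methylbut-2-enoic acid | CC(C)=CC(=O)O | starting material
3 | 7-hydroxy-2,2-dimethylchroman-4-one | CC1(C)CC(=O)c2ccc(O)cc2O1 | intermediate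
4 | 2,2-dimethylchromane-4,7-diol (racemic) | CC1(C)CC(O)c2ccc(O)cc2O1 | intermediate
5 | 2,2-dimethyl-2H-chromen-7-ol | CC1(C)C=Cc2ccc(O)cc2O1 | intermediate
6 | 7-hydroxy-2,2-dimethyl-2H-chromene-6-carbaldehyde | CC1(C)C=Cc2cc(C=O)c(O)cc2O1 | intermediate
7 | 7-(TBSO)-2,2-dimethyl-2H-chromene-6-carbaldehyde | CC1(C)C=Cc2cc(C=O)c(O[Si](C)(C)C(C)(C)C)cc2O1 | intermediate
8 | 5-bromo-2,4-dihydroxybenzaldehyde | O=Cc1cc(Br)c(O)cc1O | starting material
9 | 5-bromo-2-hydroxy-4-[(2-methylbut-3-yn-2-yl)oxy]benzaldehyde | O=Cc1cc(Br)c(OC(C)(C)C#C)cc1O | intermediate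
10 | 2-(allyloxy)-5-bromo-4-[(2-methylbut-3-yn-2-yl)oxy]benzaldehyde | O=Cc1cc(Br)c(OC(C)(C)C#C)cc1OCC=C | intermediate
11 | 2-(allyloxy)-5-bromo-4-[(2-methylbut-3-yn-2-yl)oxy]phenyl formate | O=COc1cc(Br)c(OC(C)(C)C#C)cc1OCC=C | intermediate
12 | 2-(allyloxy)-5-bromo-4-[(2-methylbut-3-yn-2-yl)oxy]phenol | Oc1cc(Br)c(OC(C)(C)C#C)cc1OCC=C | intermediate
13 | [2-(allyloxy)-5-bromo-4-[(2-methylbut-3-yn-2-yl)oxy]phenoxy]triisopropylsilane | CC(C)[Si](Oc1cc(Br)c(OC(C)(C)C#C)cc1OCC=C)(C(C)C)C(C)C | intermediate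
14 | [2-(allyloxy)-5-bromo-4-[(2-methylbut-3-en-2-yl)oxy]phenoxy]triisopropylsilane | CC(C)[Si](Oc1cc(Br)c(OC(C)(C)C=C)cc1OCC=C)(C(C)C)C(C)C | intermediate
15 | 3-(allyloxy)-6-bromo-2-prenyl-4-(TIPSO)phenol | CC(C)[Si](Oc1cc(Br)c(O)c(CC=C(C)C)c1OCC=C)(C(C)C)C(C)C | intermediate
16 | [2,4-bis(allyloxy)-5-bromo-3-prenylphenoxy]triisopropylsilane | CC(C)[Si](Oc1cc(Br)c(OCC=C)c(CC=C(C)C)c1OCC=C)(C(C)C)C(C)C | intermediate
17 | [2,4-bis(allyloxy)-3-prenyl-5-(TIPSO)phenyl]lithium | CC(C)[Si](Oc1cc([Li])c(OCC=C)c(CC=C(C)C)c1OCC=C)(C(C)C)C(C)C | intermediate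
18 | 2-[2,4-bis(allyloxy)-3-prenyl-5-(TIPSO)phenyl]ethan-1-ol | CC(C)[Si](Oc1cc(CCO)c(OCC=C)c(CC=C(C)C)c1OCC=C)(C(C)C)C(C)C | intermediate
19 | 2-[2,4-bis(allyloxy)-3-prenyl-5-(TIPSO)phenyl]acetaldehyde | CC(C)[Si](Oc1cc(CC=O)c(OCC=C)c(CC=C(C)C)c1OCC=C)(C(C)C)C(C)C | intermediate
20 | 2-[2,4-bis(allyloxy)-3-prenyl-5-(TIPSO)phenyl]acetic acid | CC(C)[Si](Oc1cc(CC(=O)O)c(OCC=C)c(CC=C(C)C)c1OCC=C)(C(C)C)C(C)C | intermediate
21 | (S)-4-benzyloxazolidin-2-one | O=C1OC[C@H](Cc2ccccc2)N1 | starting material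
22 | 2-[2,4-bis(allyloxy)-3-prenyl-5-(TIPSO)phenyl]acetic pivalic anhydride | CC(C)[Si](Oc1cc(CC(=O)OC(=O)C(C)(C)C)c(OCC=C)c(CC=C(C)C)c1OCC=C)(C(C)C)C(C)C | intermediate
23 | (S)-4-benzyl-3-{2-[2,4-bis(allyloxy)-3-prenyl-5-(TIPSO)phenyl]acetyl}oxazolidin-2-one | CC(C)[Si](Oc1cc(CC(=O)N2[C@@H](Cc3ccccc3)COC2=O)c(OCC=C)c(CC=C(C)C)c1OCC=C)(C(C)C)C(C)C | intermediate
24 | Z-dibutylboron enolate of 23 | CC(C)[Si](Oc1cc(/C=C(\OB(CCCC)CCCC)N2[C@@H](Cc3ccccc3)COC2=O)c(OCC=C)c(CC=C(C)C)c1OCC=C)(C(C)C)C(C)C | intermediate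
25 | dibutylboron aldolate of 26 | O=C([C@@H](c1cc(O[Si](C(C)C)(C(C)C)C(C)C)c(OCC=C)c(CC=C(C)C)c1OCC=C)[C@H](OB(CCCC)CCCC)c1cc2C=CC(C)(C)Oc2cc1O[Si](C)(C)C(C)(C)C)N1[C@@H](Cc2ccccc2)COC1=O | intermediate
26 | (S)-4-benzyl-3-{(2S,3S)-2-[2,4-bis(allyloxy)-3-prenyl-5-(TIPSO)phenyl]-3-hydroxy-3-[7-(TBSO)-2,2-dimethyl-2H-chromen-6-yl]propanoyl}oxazolidin-2-one | O=C([C@@H](c1cc(O[Si](C(C)C)(C(C)C)C(C)C)c(OCC=C)c(CC=C(C)C)c1OCC=C)[C@H](O)c1cc2C=CC(C)(C)Oc2cc1O[Si](C)(C)C(C)(C)C)N1[C@@H](Cc2ccccc2)COC1=O | intermediate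
27 | (S)-4-benzyl-3-{(2S,3S)-2-[2,4-bis(allyloxy)-3-prenyl-5-(TIPSO)phenyl]-3-(TBSO)-3-[7-(TBSO)-2,2-dimethyl-2H-chromen-6-yl]propanoyl}oxazolidin-2-one | O=C([C@@H](c1cc(O[Si](C(C)C)(C(C)C)C(C)C)c(OCC=C)c(CC=C(C)C)c1OCC=C)[C@H](O[Si](C)(C)C(C)(C)C)c1cc2C=CC(C)(C)Oc2cc1O[Si](C)(C)C(C)(C)C)N1[C@@H](Cc2ccccc2)COC1=O | intermediate
28 | (2R,3S)-2-[2,4-bis(allyloxy)-3-prenyl-5-(TIPSO)phenyl]-3-(TBSO)-3-[7-(TBSO)-2,2-dimethyl-2H-chromen-6-yl]propan-1-ol | OC[C@@H](c1cc(O[Si](C(C)C)(C(C)C)C(C)C)c(OCC=C)c(CC=C(C)C)c1OCC=C)[C@H](O[Si](C)(C)C(C)(C)C)c1cc2C=CC(C)(C)Oc2cc1O[Si](C)(C)C(C)(C)C | intermediate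
29 | (2R,3S)-2-[2,4-bis(allyloxy)-5-hydroxy-3-prenylphenyl]-3-(TBSO)-3-(7-hydroxy-2,2-dimethyl-2H-chromen-6-yl)propan-1-ol | OC[C@@H](c1cc(O)c(OCC=C)c(CC=C(C)C)c1OCC=C)[C@H](O[Si](C)(C)C(C)(C)C)c1cc2C=CC(C)(C)Oc2cc1O | intermediate
30 | 2,4-bis(allyloxy)-5-[(6S,7R)-6-(TBSO)-2,2-dimethyl-7,8-dihydro-2H,6H-pyrano[3,2-g]chromen-7-yl]-3-prenylphenol | C1[C@@H](c2cc(O)c(OCC=C)c(CC=C(C)C)c2OCC=C)[C@H](O[Si](C)(C)C(C)(C)C)c2cc3C=CC(C)(C)Oc3cc2O1 | intermediate
31 | (6S,7R)-7-{2,4-bis(allyloxy)-5-[(2-methylbut-3-yn-2-yl)oxy]-3-prenylphenyl}-6-(TBSO)-2,2-dimethyl-7,8-dihydro-2H,6H-pyrano[3,2-g]chromene | C1[C@@H](c2cc(OC(C)(C)C#C)c(OCC=C)c(CC=C(C)C)c2OCC=C)[C@H](O[Si](C)(C)C(C)(C)C)c2cc3C=CC(C)(C)Oc3cc2O1 | intermediate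
32 | (6S,7R)-7-[6,8-bis(allyloxy)-2,2-dimethyl-7-prenyl-2H-chromen-5-yl]-6-(TBSO)-2,2-dimethyl-7,8-dihydro-2H,6H-pyrano[3,2-g]chromene | C1[C@@H](c2c3C=CC(C)(C)Oc3c(OCC=C)c(CC=C(C)C)c2OCC=C)[C@H](O[Si](C)(C)C(C)(C)C)c2cc3C=CC(C)(C)Oc3cc2O1 | intermediate
33 | 5-[(6S,7R)-6-(TBSO)-2,2-dimethyl-7,8-dihydro-2H,6H-pyrano[3,2-g]chromen-7-yl]-2,2-dimethyl-7-prenyl-2H-chromene-6,8-diol | C1[C@@H](c2c3C=CC(C)(C)Oc3c(O)c(CC=C(C)C)c2O)[C@H](O[Si](C)(C)C(C)(C)C)c2cc3C=CC(C)(C)Oc3cc2O1 | intermediate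
34 | 5-[(6S,7R)-6-hydroxy-2,2-dimethyl-7,8-dihydro-2H,6H-pyrano[3,2-g]chromen-7-yl]-2,2-dimethyl-7-prenyl-2H-chromene-6,8-diol | C1[C@@H](c2c3C=CC(C)(C)Oc3c(O)c(CC=C(C)C)c2O)[C@H](O)c2cc3C=CC(C)(C)Oc3cc2O1 | intermediate
35 | Lespecyrtin E4, (6aR,11aR)-cis-pterocarpan | CC(C)=CCc1c(O)c2c(c3c1O[C@H]1c4cc5c(cc4OC[C@@H]31)OC(C)(C)C=C5)C=CC(C)(C)O2 | target

## Step count and risks

Total step count: 25 (steps 1–5 ring A aldehyde, steps 6–16 ring D imide, steps 17–25 union and endgame).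
Longest linear sequence: 20 steps (8 to 35, steps 6–25).

**Step 17 (aldol).** The electron-rich ortho-silyloxy aldehyde may react sluggishly or with poor diastereoselectivity with the boron enolate. The fallback sets out from acid 20 and uses a chlorotitanium enolate of a thiazolidinethione in place of the boron enolate of the oxazolidinone. Acid 20 is coupled with (S)-4-benzylthiazolidine-2-thione (EDC·HCl, DMAP, CH2Cl2) to give (S)-1-(4-benzyl-2-thioxothiazolidin-3-yl)-2-[2,4-bis(allyloxy)-3-prenyl-5-(TIPSO)phenyl]ethan-1-one F5. Enolisation with TiCl4, i-Pr2NEt and N-methyl-2-pyrrolidinone in CH2Cl2 and addition of 7 at −78 °C gives the same-sense (2S,3S) syn adduct, the thiazolidinethione aldol adduct F6. Silylation with TBSOTf/2,6-lutidine gives its benzylic TBS ether F7, and LiBH4 reduction removes the auxiliary and comes back to the route at 28.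

**Step 13 (aryllithium and ethylene oxide).** The BF3-mediated epoxide opening by a hindered ortho-allyloxy aryllithium may be low-yielding. The fallback sets out from 16 and replaces the two-carbon epoxide opening and alcohol oxidation by formylation and a one-carbon Wittig homologation. After the same exchange (n-BuLi, −78 °C) the anion is quenched with DMF to give 2,4-bis(allyloxy)-3-prenyl-5-(TIPSO)benzaldehyde F3. Wittig reaction with (methoxymethyl)triphenylphosphonium chloride and KN(SiMe3)2 in THF gives the methyl enol ether 1-(2-methoxyvinyl)-2,4-bis(allyloxy)-3-prenyl-5-(TIPSO)benzene F4 (E/Z mixture). Brief hydrolysis with dilute aqueous HCl in THF at rt comes back to the route at 19, skipping alcohol 18 and step 14.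

**Step 4 (ortho-formylation).** C6/C8 regioselectivity or the stability of the free hydroxychromene may be inadequate. The fallback sets out from 5 and replaces the magnesium-chelate formylation of the free phenol by electrophilic formylation of an ether. Phenol 5 is allylated (allyl bromide, K2CO3, acetone) to 7-(allyloxy)-2,2-dimethyl-2H-chromene F1. Vilsmeier–Haack formylation (POCl3, DMF, 0 °C → rt, then aqueous NaOAc) goes para to the ring oxygen and gives 7-(allyloxy)-2,2-dimethyl-2H-chromene-6-carbaldehyde F2. Deallylation with Pd(PPh3)4 and morpholine in THF comes back to the route at 6.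

## Further compounds

F1 | step 4 | 7-(allyloxy)-2,2-dimethyl-2H-chromene | CC1(C)C=Cc2ccc(OCC=C)cc2O1
F2 | step 4 | 7-(allyloxy)-2,2-dimethyl-2H-chromene-6-carbaldehyde | CC1(C)C=Cc2cc(C=O)c(OCC=C)cc2O1
F3 | step 13 | 2,4-bis(allyloxy)-3-prenyl-5-(TIPSO)benzaldehyde | CC(C)[Si](Oc1cc(C=O)c(OCC=C)c(CC=C(C)C)c1OCC=C)(C(C)C)C(C)C
F4 | step 13 | 1-(2-methoxyvinyl)-2,4-bis(allyloxy)-3-prenyl-5-(TIPSO)benzene (E/Z mixture) | CC(C)[Si](Oc1cc(C=COC)c(OCC=C)c(CC=C(C)C)c1OCC=C)(C(C)C)C(C)C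
F5 | step 17 | (S)-1-(4-benzyl-2-thioxothiazolidin-3-yl)-2-[2,4-bis(allyloxy)-3-prenyl-5-(TIPSO)phenyl]ethan-1-one | CC(C)[Si](Oc1cc(CC(=O)N2[C@@H](Cc3ccccc3)CSC2=S)c(OCC=C)c(CC=C(C)C)c1OCC=C)(C(C)C)C(C)C
F6 | step 17 | (2S,3S)-1-[(S)-4-benzyl-2-thioxothiazolidin-3-yl]-2-[2,4-bis(allyloxy)-3-prenyl-5-(TIPSO)phenyl]-3-hydroxy-3-[7-(TBSO)-2,2-dimethyl-2H-chromen-6-yl]propan-1-one | O=C([C@@H](c1cc(O[Si](C(C)C)(C(C)C)C(C)C)c(OCC=C)c(CC=C(C)C)c1OCC=C)[C@H](O)c1cc2C=CC(C)(C)Oc2cc1O[Si](C)(C)C(C)(C)C)N1[C@@H](Cc2ccccc2)CSC1=S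
F7 | step 17 | (2S,3S)-1-[(S)-4-benzyl-2-thioxothiazolidin-3-yl]-2-[2,4-bis(allyloxy)-3-prenyl-5-(TIPSO)phenyl]-3-(TBSO)-3-[7-(TBSO)-2,2-dimethyl-2H-chromen-6-yl]propan-1-one | O=C([C@@H](c1cc(O[Si](C(C)C)(C(C)C)C(C)C)c(OCC=C)c(CC=C(C)C)c1OCC=C)[C@H](O[Si](C)(C)C(C)(C)C)c1cc2C=CC(C)(C)Oc2cc1O[Si](C)(C)C(C)(C)C)N1[C@@H](Cc2ccccc2)CSC1=S
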